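Slowness is what the red run shows: after 15.0 h the product stands at 6.4 % of the charge, with 31.2 % of the substrate fed by then.

| setting | red | Wednesday's | Saturday's |
|---|---|---|---|
| substrate | 0.065 M (fed, over 2.0 d) | 0.065 M | 0.065 M (fed, over 2.0 d) |
| reagent | 2.2 equiv | 1.50 equiv | 1.50 equiv |
| free catalyst | 0.1 mol% | 0.1 mol% | 0.1 mol% |
| remark | run made earlier; the fed solution adds 0.10 times the starting volume | everything together at the start, the whole solution of substrate included, so that from the start the volume is larger by 0.10 times the starting volume | the fed solution adds 0.10 times the starting volume |
| time |  | 0.60 d | 2.0 d |

- red (time / h: product / %): 1.00: 0.1; 2.50: 0.1; 6.00: 1.1; 15.0: 6.4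

(each reading ± 0.3 percentage points)

- charges are per starting volume, the dose included; the dosed solution carries all of it
- steps under discussion: substrate + free catalyst <-> catalyst intermediate A; reagent + catalyst intermediate A -> catalyst intermediate B; catalyst intermediate B -> by-product + catalyst intermediate C; catalyst intermediate C -> free catalyst + product; free catalyst -> spent catalyst
- percentages count the whole charge, also what has not yet gone in

1. the flask that ends with the higher amount of product, in percent of the substrate charged, or "neither" when 2 percentage points or less lies between them (Wednesday's / Saturday's / neither)
2. final product, as a percentage of the substrate charged, in Wednesday's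
3. final product, as a percentage of the substrate charged, in Saturday's

Read row by row, the first two entries, 0.1 % and 0.1 %, disappear in a scatter of 0.3 percentage points, so the last two rows carry the information. Follow one substrate molecule: once in the flask, take it to have a steady chance per hour, k, of becoming product, a pseudo-first-order constant. Product P is then k times the exposure E, the time integral of the substrate standing in the flask as a share of the charge. With a steady feed over the dosing time t_f, and P growing with the square of time t, E = t·t/(2t_f) − P·t/3. The last row gives E = 2.02 h, so the substrate's chance per hour in the red run reads k = 0.0316 h⁻¹, a reading that carries the scatter of its row. The third row tests this: its exposure predicts 1.12 %, and the reading is 1.1 %.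

My own reckoning assumes k proportional to the concentrations of reagent and catalyst, which the red run cannot test, and it takes the red reading as belonging to the starting volume. Saturday's, at its mean volume, has 0.0196 h⁻¹. Wednesday's, diluted fully from the start, has 0.0178 h⁻¹. Every molecule in Wednesday's gets 0.60 d, giving 22.6 %. A molecule in Saturday's gets 24.0 h on average, and averaging over entry times gives 35.1 %. This counts neither reagent used nor catalyst lost.

The forecast gives 21 % for Wednesday's and 30 % for Saturday's, with Saturday's ahead. Its Saturday's figure lies below my 35.1 %, and its ground for shading is: “Catalyst death would hit this run harder, since substrate stays low and the time is long”.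

The simulation gives 23.0 % in Wednesday's and 35.1 % in Saturday's, so Saturday's ends higher.

    substrate + free catalyst ⇌ catalyst intermediate A (K = 37.0 L mol⁻¹, k = 11.0 L mol⁻¹ min⁻¹)
    reagent + catalyst intermediate A → catalyst intermediate B (k = 84.0 L mol⁻¹ min⁻¹)
    catalyst intermediate B → by-product + catalyst intermediate C (k = 0.870 min⁻¹)
    catalyst intermediate C → free catalyst + product (k = 2.00 min⁻¹)
    free catalyst → spent catalyst (k = 1.70 × 10⁻⁴ min⁻¹)

Read back from its final product, Wednesday's has a chance per hour of 0.0181 h⁻¹, beside the reckoned 0.0178 h⁻¹. Saturday's ends 5.1 points above the forecast, with 29.9 % of its catalyst as spent catalyst. The neighbouring flask is Wednesday's left until 2.5 d, with the same amounts; the reckoned 0.0178 h⁻¹, carried over unchanged, gives 65.6 % there. That neighbouring flask reads 67.3 % product, with 33 % of the substrate still unbound.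

The numbers in the tables stem from a simulated flask on assumed constants; the scatter is artificial.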